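**Strategy.** Everything rests on disconnecting C4–C5 of the dihydropyran. Ring carbon C3 carries two CH2 groups, ring C4 and the acetoxymethyl carbon; joined through the oxygen of that arm they form a 3-substituted oxetane, while O1–C6=C5 is an enol ether that is nucleophilic at C5. A Lewis acid should therefore isomerize an (R)-aryl(oxetan-3-yl)methyl (E)-2-(benzofuran-2-yl)vinyl ether, both phenols acetylated, into the trans dihydropyran: one operation forms the C4–C5 bond, the pyran ring and the C3 stereocentre and frees the hydroxymethyl arm. The (R) carbinol comes from asymmetric reduction of an aryl oxetanyl ketone, the enol ether from copper-catalysed O-vinylation with a benzofuranylvinyl iodide.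

Key step: step 14

Remark: the facial sense of the ketone reduction in step 4 is assigned by analogy with acetophenone-type ketones; should the oxetanyl ketone respond in the opposite sense, the (S,S)-catalyst would be used.

Step 1
Reactants: 1 4-bromo-2-methoxyphenol
Product: 2 (4-bromo-2-methoxyphenoxy)triisopropylsilane
Conditions: TIPSCl, imidazole, DMF, 23 °C
Reagents that add atoms: triisopropylsilyl chloride, CC(C)[Si](Cl)(C(C)C)C(C)C
Why: Silyl ether protection of the phenol; the hindered triisopropylsilyl group should survive Grignard formation, the reduction and carbonate base and is removable later with fluoride.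

Step 2
Reactants: 3 oxetane-3-carboxylic acid
Product: 5 N-methoxy-N-methyloxetane-3-carboxamide, via 1-(oxetane-3-carbonyl)imidazole 4 (not isolated)
Conditions: CDI, CH2Cl2, 23 °C; then MeNH(OMe)·HCl, 23 °C
Reagents that add atoms: N,O-dimethylhydroxylamine hydrochloride, CNOC.Cl
Why: Weinreb amide formation by way of the acylimidazole runs under neutral conditions, which avoids the acid-promoted isomerization to which oxetane-3-carboxylic acid derivatives are prone.

Step 3
Reactants: 2 (4-bromo-2-methoxyphenoxy)triisopropylsilane; 5 N-methoxy-N-methyloxetane-3-carboxamide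
Product: 7 [3-methoxy-4-(triisopropylsilyloxy)phenyl](oxetan-3-yl)methanone, via arylmagnesium bromide 6 (not isolated)
Conditions: Mg, THF, 40 °C; then 5, 0 °C; H2O
Reagents that add atoms: none
Why: Weinreb ketone synthesis: the magnesium-chelated tetrahedral adduct does not collapse before work-up, so the aryl Grignard reagent adds once, and the oxetane ring is inert to Grignard reagents at 0 °C without Lewis acid.

Step 4
Reactants: 7 [3-methoxy-4-(triisopropylsilyloxy)phenyl](oxetan-3-yl)methanone
Product: 8 (R)-[3-methoxy-4-(triisopropylsilyloxy)phenyl](oxetan-3-yl)methanol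
Conditions: RuCl[(R,R)-TsDPEN](p-cymene) (1 mol %), HCO2H/Et3N (amine in excess), CH2Cl2, 25 °C
Reagents that add atoms: none
Why: Noyori asymmetric transfer hydrogenation: the (R,R)-catalyst is expected to place the aryl group next to the cymene ligand (CH–π contact) and to deliver hydride to the face that gives the (R)-carbinol, as it does for acetophenones, while the amine-rich formate medium leaves oxetane and silyl ether intact.

Step 5
Reactants: 9 4-bromo-2,5-dimethoxybenzaldehyde
Product: 10 4-bromo-2-hydroxy-5-methoxybenzaldehyde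
Conditions: BCl3, CH2Cl2, −78 to 0 °C; H2O
Reagents that add atoms: none
Why: Chelation-directed ether cleavage: BCl3 bound to the aldehyde oxygen removes only the methyl group of the ortho methoxy group through a six-membered chelate, the 5-methoxy group having no such neighbour.

Step 6
Reactants: 10 4-bromo-2-hydroxy-5-methoxybenzaldehyde; 11 bromoacetaldehyde diethyl acetal
Product: 12 4-bromo-2-(2,2-diethoxyethoxy)-5-methoxybenzaldehyde
Conditions: K2CO3, NaI (cat.), DMF, 110 °C
Reagents that add atoms: none
Why: Williamson ether synthesis: the potassium phenoxide displaces the primary bromide (iodide catalysis), and the diethyl acetal is stable to base.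

Step 7
Reactants: 12 4-bromo-2-(2,2-diethoxyethoxy)-5-methoxybenzaldehyde
Product: 13 6-bromo-5-methoxy-1-benzofuran-2-carbaldehyde
Conditions: AcOH, 110 °C
Reagents that add atoms: none
Why: Acid unmasks the aryloxyacetaldehyde, whose enol adds to the neighbouring formyl group and dehydrates (intramolecular aldol condensation) to the aromatic benzofuran-2-carbaldehyde.

Step 8
Reactants: 13 6-bromo-5-methoxy-1-benzofuran-2-carbaldehyde
Product: 15 6-acetyl-5-methoxy-1-benzofuran-2-carbaldehyde, via 6-(1-ethoxyvinyl)-5-methoxy-1-benzofuran-2-carbaldehyde 14 (not isolated)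
Conditions: Bu3SnC(OEt)=CH2, Pd(PPh3)2Cl2 (5 mol %), toluene, 100 °C; then 1 M HCl, THF, 23 °C
Reagents that add atoms: tributyl(1-ethoxyvinyl)stannane, CCCC[Sn](CCCC)(CCCC)C(=C)OCC; water, O
Why: Stille coupling of the aryl bromide with the acetyl-anion equivalent under neutral conditions spares the aldehyde, and dilute acid hydrolyses the enol ether to the methyl ketone.

Step 9
Reactants: 15 6-acetyl-5-methoxy-1-benzofuran-2-carbaldehyde
Product: 16 6-acetyl-5-hydroxy-1-benzofuran-2-carbaldehyde
Conditions: BCl3, CH2Cl2, −78 to 0 °C; H2O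
Reagents that add atoms: none
Why: The same chelation-directed BCl3 demethylation, now steered by the acetyl group to the adjacent 5-methoxy group, frees the phenol without touching aldehyde or furan.

Step 10
Reactants: 16 6-acetyl-5-hydroxy-1-benzofuran-2-carbaldehyde
Product: 17 6-acetyl-5-(triisopropylsilyloxy)-1-benzofuran-2-carbaldehyde
Conditions: TIPSCl, imidazole, DMF, 40 °C
Reagents that add atoms: triisopropylsilyl chloride, CC(C)[Si](Cl)(C(C)C)C(C)C
Why: Silyl ether protection of the chelated phenol gives a base-stable group for the copper coupling, and the imidazole conditions do not enolize the methyl ketone.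

Step 11
Reactants: 17 6-acetyl-5-(triisopropylsilyloxy)-1-benzofuran-2-carbaldehyde
Product: 18 1-{2-[(E)-2-iodovinyl]-5-(triisopropylsilyloxy)-1-benzofuran-6-yl}ethanone
Conditions: CrCl2, CHI3, THF, 0 to 23 °C
Reagents that add atoms: iodoform, IC(I)I
Why: Takai olefination: the iodoform-derived geminal dichromium reagent adds to the aldehyde far faster than to the hindered aryl methyl ketone and eliminates to the (E)-vinyl iodide.

Step 12
Reactants: 8 (R)-[3-methoxy-4-(triisopropylsilyloxy)phenyl](oxetan-3-yl)methanol; 18 1-{2-[(E)-2-iodovinyl]-5-(triisopropylsilyloxy)-1-benzofuran-6-yl}ethanone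
Product: 19 1-{2-[(E)-2-{(R)-[3-methoxy-4-(triisopropylsilyloxy)phenyl](oxetan-3-yl)methoxy}vinyl]-5-(triisopropylsilyloxy)-1-benzofuran-6-yl}ethanone
Conditions: CuI (10 mol %), 3,4,7,8-tetramethyl-1,10-phenanthroline (20 mol %), Cs2CO3, toluene, 80 °C
Reagents that add atoms: none
Why: Ullmann-type copper-catalysed C–O coupling of the caesium alkoxide with the vinyl iodide retains the (E) geometry and does not touch the carbinol C–O bond, so the (R) centre is carried over unchanged.

Step 13
Reactants: 19 1-{2-[(E)-2-{(R)-[3-methoxy-4-(triisopropylsilyloxy)phenyl](oxetan-3-yl)methoxy}vinyl]-5-(triisopropylsilyloxy)-1-benzofuran-6-yl}ethanone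
Product: 21 6-acetyl-2-[(E)-2-{(R)-(4-acetoxy-3-methoxyphenyl)(oxetan-3-yl)methoxy}vinyl]-1-benzofuran-5-yl acetate, via bisphenol 20 (not isolated)
Conditions: TBAF/AcOH (1:1), THF, 0 °C; then Ac2O, pyridine, DMAP (cat.), 0 to 23 °C
Reagents that add atoms: acetic anhydride, CC(=O)OC(C)=O
Why: Fluoride cleaves both aryl silyl ethers, the acetic acid buffer keeps the para-hydroxybenzyl vinyl ether protonated so that it cannot expel the enolate through a quinone methide, and acetylation in the same flask gives the diacetate (protecting-group exchange).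

Step 14
Reactants: 21 6-acetyl-2-[(E)-2-{(R)-(4-acetoxy-3-methoxyphenyl)(oxetan-3-yl)methoxy}vinyl]-1-benzofuran-5-yl acetate
Product: 22 6-acetyl-2-[(2R,3S)-2-(4-acetoxy-3-methoxyphenyl)-3-(hydroxymethyl)-3,4-dihydro-2H-pyran-5-yl]-1-benzofuran-5-yl acetate (aryl and hydroxymethyl trans)
Conditions: Sc(OTf)3 (10 mol %), 2,6-di-tert-butyl-4-methylpyridine (20 mol %), 4 Å MS, CH2Cl2 (0.01 M), −20 to 23 °C
Reagents that add atoms: none
Why: Proposed new method: Sc(OTf)3 should bind the oxetane oxygen, the strongest donor in 21, whereupon enol ether carbon C5 opens the strained ring at one CH2 group in an intramolecular SN2 reaction that forms C4–C5, and the resulting O1=C6 oxocarbenium ion loses its acidic C5 proton, relayed by the hindered pyridine to the released alkoxide, so that the conjugated C5=C6 enol ether and the free hydroxymethyl group result from a net isomerization. The closest known reactions are Lewis acid openings of oxetanes by silyl enol ethers and catalytic desymmetrizations of 3-substituted oxetanes by tethered heteroatom or arene nucleophiles; a plain alkyl enol ether has not served as the tethered nucleophile. The pyran ring closes in the 6-(enolendo)-exo-tet mode, which is stereoelectronically allowed, and the (E) enol ether can adopt the required cisoid arrangement about O1–C6 because only hydrogen is cis to O1 at C5. The new stereocentre C3 is controlled by the (R) centre C2: backside attack forces the departing CH2–O arm anti to the forming bond (equatorial at C3), and only attack on the CH2 group that leaves the C2 aryl group pseudo-equatorial, away from the face of the oxetane, is unstrained, which gives the trans (2R,3S) product. The step needs chemoselectivity for oxetane activation over ionization of the benzylic C2–O1 bond and over protonation of the enol ether, and this is secured by the electron-poor acetoxyaryl group, the acceptor-substituted enol ether, the proton scavenger, the sieves and the high dilution. Should the released alkoxide add to C6, the bridged acetal is expected to reopen under the same Lewis acid and drain to the conjugated enol ether.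

Step 15
Reactants: 22 6-acetyl-2-[(2R,3S)-2-(4-acetoxy-3-methoxyphenyl)-3-(hydroxymethyl)-3,4-dihydro-2H-pyran-5-yl]-1-benzofuran-5-yl acetate
Product: 23 [(2R,3S)-5-(5-acetoxy-6-acetyl-1-benzofuran-2-yl)-2-(4-acetoxy-3-methoxyphenyl)-3,4-dihydro-2H-pyran-3-yl]methyl acetate
Conditions: Ac2O, pyridine, DMAP (cat.), CH2Cl2, 0 °C
Reagents that add atoms: acetic anhydride, CC(=O)OC(C)=O
Why: DMAP-catalysed acetylation of the only free hydroxyl group, the primary alcohol, under conditions that leave enol ether and aryl acetates alone.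

Step 16
Reactants: 23 [(2R,3S)-5-(5-acetoxy-6-acetyl-1-benzofuran-2-yl)-2-(4-acetoxy-3-methoxyphenyl)-3,4-dihydro-2H-pyran-3-yl]methyl acetate
Product: 24 propolis-benzofuran A, [(2R,3S)-5-(6-acetyl-5-hydroxy-1-benzofuran-2-yl)-2-(4-hydroxy-3-methoxyphenyl)-3,4-dihydro-2H-pyran-3-yl]methyl acetate
Conditions: NH4OAc, MeOH/H2O (4:1), 23 °C
Reagents that add atoms: none
Why: Chemoselective transesterification: aryl acetates, which release phenoxide leaving groups, are cleaved by ammonium acetate in aqueous methanol at neutral pH much faster than the primary alkyl acetate, and the neutral medium avoids acetyl migration and quinone methide opening at C2.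

**Compound list**

1 | 4-bromo-2-methoxyphenol | COc1cc(Br)ccc1O | starting material
2 | (4-bromo-2-methoxyphenoxy)triisopropylsilane | COc1cc(Br)ccc1O[Si](C(C)C)(C(C)C)C(C)C | intermediate
3 | oxetane-3-carboxylic acid | OC(=O)C1COC1 | starting material
4 | 1-(oxetane-3-carbonyl)imidazole | O=C(C1COC1)n1ccnc1 | intermediate (not isolated)
5 | N-methoxy-N-methyloxetane-3-carboxamide | CON(C)C(=O)C1COC1 | intermediate
6 | [3-methoxy-4-(triisopropylsilyloxy)phenyl]magnesium bromide | COc1cc([Mg]Br)ccc1O[Si](C(C)C)(C(C)C)C(C)C | intermediate (not isolated)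
7 | [3-methoxy-4-(triisopropylsilyloxy)phenyl](oxetan-3-yl)methanone | COc1cc(C(=O)C2COC2)ccc1O[Si](C(C)C)(C(C)C)C(C)C | intermediate
8 | (R)-[3-methoxy-4-(triisopropylsilyloxy)phenyl](oxetan-3-yl)methanol | COc1cc([C@H](O)C2COC2)ccc1O[Si](C(C)C)(C(C)C)C(C)C | intermediate
9 | 4-bromo-2,5-dimethoxybenzaldehyde | COc1cc(C=O)c(OC)cc1Br | starting material
10 | 4-bromo-2-hydroxy-5-methoxybenzaldehyde | COc1cc(C=O)c(O)cc1Br | intermediate
11 | bromoacetaldehyde diethyl acetal | CCOC(CBr)OCC | starting material
12 | 4-bromo-2-(2,2-diethoxyethoxy)-5-methoxybenzaldehyde | CCOC(COc1cc(Br)c(OC)cc1C=O)OCC | intermediate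
13 | 6-bromo-5-methoxy-1-benzofuran-2-carbaldehyde | COc1cc2cc(C=O)oc2cc1Br | intermediate
14 | 6-(1-ethoxyvinyl)-5-methoxy-1-benzofuran-2-carbaldehyde | CCOC(=C)c1cc2oc(C=O)cc2cc1OC | intermediate (not isolated)
15 | 6-acetyl-5-methoxy-1-benzofuran-2-carbaldehyde | COc1cc2cc(C=O)oc2cc1C(C)=O | intermediate
16 | 6-acetyl-5-hydroxy-1-benzofuran-2-carbaldehyde | CC(=O)c1cc2oc(C=O)cc2cc1O | intermediate
17 | 6-acetyl-5-(triisopropylsilyloxy)-1-benzofuran-2-carbaldehyde | CC(=O)c1cc2oc(C=O)cc2cc1O[Si](C(C)C)(C(C)C)C(C)C | intermediate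
18 | 1-{2-[(E)-2-iodovinyl]-5-(triisopropylsilyloxy)-1-benzofuran-6-yl}ethanone | CC(=O)c1cc2oc(/C=C/I)cc2cc1O[Si](C(C)C)(C(C)C)C(C)C | intermediate
19 | 1-{2-[(E)-2-{(R)-[3-methoxy-4-(triisopropylsilyloxy)phenyl](oxetan-3-yl)methoxy}vinyl]-5-(triisopropylsilyloxy)-1-benzofuran-6-yl}ethanone | COc1cc([C@H](O/C=C/c2cc3cc(O[Si](C(C)C)(C(C)C)C(C)C)c(C(C)=O)cc3o2)C2COC2)ccc1O[Si](C(C)C)(C(C)C)C(C)C | intermediate
20 | 1-{5-hydroxy-2-[(E)-2-{(R)-(4-hydroxy-3-methoxyphenyl)(oxetan-3-yl)methoxy}vinyl]-1-benzofuran-6-yl}ethanone | COc1cc([C@H](O/C=C/c2cc3cc(O)c(C(C)=O)cc3o2)C2COC2)ccc1O | intermediate (not isolated)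
21 | 6-acetyl-2-[(E)-2-{(R)-(4-acetoxy-3-methoxyphenyl)(oxetan-3-yl)methoxy}vinyl]-1-benzofuran-5-yl acetate | COc1cc([C@H](O/C=C/c2cc3cc(OC(C)=O)c(C(C)=O)cc3o2)C2COC2)ccc1OC(C)=O | intermediate
22 | 6-acetyl-2-[(2R,3S)-2-(4-acetoxy-3-methoxyphenyl)-3-(hydroxymethyl)-3,4-dihydro-2H-pyran-5-yl]-1-benzofuran-5-yl acetate | COc1cc([C@@H]2OC=C(c3cc4cc(OC(C)=O)c(C(C)=O)cc4o3)C[C@H]2CO)ccc1OC(C)=O | intermediate
23 | [(2R,3S)-5-(5-acetoxy-6-acetyl-1-benzofuran-2-yl)-2-(4-acetoxy-3-methoxyphenyl)-3,4-dihydro-2H-pyran-3-yl]methyl acetate | COc1cc([C@@H]2OC=C(c3cc4cc(OC(C)=O)c(C(C)=O)cc4o3)C[C@H]2COC(C)=O)ccc1OC(C)=O | intermediate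
24 | propolis-benzofuran A, [(2R,3S)-5-(6-acetyl-5-hydroxy-1-benzofuran-2-yl)-2-(4-hydroxy-3-methoxyphenyl)-3,4-dihydro-2H-pyran-3-yl]methyl acetate | COc1cc([C@@H]2OC=C(c3cc4cc(O)c(C(C)=O)cc4o3)C[C@H]2COC(C)=O)ccc1O | target

**Step count and risks**

Total: 16 steps. Longest linear sequence: 12 steps (steps 5 to 16, from 9 to 24).

Steps most likely to fail:

1. Step 14. The released alkoxide may add to the O1=C6 oxocarbenium ion and hold the material as a bridged bicyclic acetal, the benzylic C2–O1 bond may ionize (1,3-shift or loss of the enol ether), or the two oxetane CH2 groups may be attacked with little discrimination. The fallback uses known chemistry and a different set of disconnections: C2/C3 by aldol reaction, O1–C6 by alkynol cycloisomerization, the benzofuran by cross-coupling. It sets out from bromide 2 and aldehyde 17 and returns to the route at target 24. Bromide 2 is lithiated (n-BuLi, THF, −78 °C) and formylated with DMF to 3-methoxy-4-(triisopropylsilyloxy)benzaldehyde F1. Pent-4-ynoic acid, pivaloyl chloride and (R)-4-benzyloxazolidin-2-one give (R)-4-benzyl-3-(pent-4-ynoyl)oxazolidin-2-one F2. Its dibutylboron enolate (Bu2BOTf, i-Pr2NEt, CH2Cl2, −78 °C) is added to F1 in an Evans syn-aldol reaction, which should give the (2R,3R) aldol adduct F3 with both stereocentres in the relationship that becomes trans in the ring. LiBH4 (THF, MeOH, 0 °C) removes the auxiliary to give the (1R,2S) 2-propargylpropane-1,3-diol F4. AcCl with 2,4,6-collidine (CH2Cl2, −78 °C) acetylates the primary hydroxyl group to the alkynol monoacetate F5. Tungsten-vinylidene endo-cycloisomerization (W(CO)6, DABCO, THF, hν, 60 °C) closes the (2R,3S) 2-aryl-3-(acetoxymethyl)dihydropyran F6. NIS with catalytic AgNO3 (MeCN) iodinates it at C5 to the 5-iododihydropyran F7. In parallel, aldehyde 17 is decarbonylated (RhCl(PPh3)3, toluene, 110 °C, Tsuji–Wilkinson reaction) to 1-[5-(triisopropylsilyloxy)-1-benzofuran-6-yl]ethanone F8. C–H borylation at the furan 2-position ([Ir(OMe)(cod)]2, 4,4′-di-tert-butyl-2,2′-bipyridine, B2pin2, THF, 60 °C) gives the benzofuran-2-yl pinacol boronate F9. Suzuki–Miyaura coupling of F7 with F9 (Pd(dppf)Cl2, K3PO4, dioxane/H2O, 50 °C) should give the bis-silyl ether of the target F10. TBAF buffered with AcOH (THF, 0 °C) then frees both phenols to give 24.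

2. Step 12. C–O bond formation at the hindered secondary alkoxide may be slow, so that carbonate-induced loss of a phenolic silyl group or dehydroiodination of the vinyl iodide takes over. The fallback replaces the Ullmann-type coupling by an oxidative Chan–Lam-type etherification with an alkenylboron reagent at room temperature. It sets out from aldehyde 17 and alcohol 8 and returns at enol ether 19. Aldehyde 17 is homologated with Cl2CHBpin, CrCl2 and LiI (THF, 23 °C, the boron variant of the Takai olefination) to the (E)-alkenyl pinacol boronate F11. KHF2 in aqueous MeCN, a solvent in which fluoride attacks phenolic silyl ethers only slowly, converts it into the potassium (E)-alkenyltrifluoroborate F12. F12 and alcohol 8 are coupled with Cu(OAc)2 (cat.), DMAP and 4 Å MS under O2 in CH2Cl2 at 23 °C to give 19 with the alkene geometry retained.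

3. Step 4. Facial selectivity may be poor or hydride transfer slow, because the ketone carries a branched oxetanyl group next to the carbonyl group and an electron-rich aryl group. The fallback is a Corey–Bakshi–Shibata reduction with (S)-2-methyl-CBS-oxazaborolidine (20 mol %) and BH3·SMe2 in THF at −20 °C. Here the face is chosen by the steric difference between aryl and oxetanyl on the boron-bound ketone, not by an arene CH–π contact, and the (R)-alcohol is expected. It sets out from ketone 7, returns at alcohol 8 and makes no new compound (entry F0).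

**Further compounds**

F1 | step 14 | 3-methoxy-4-(triisopropylsilyloxy)benzaldehyde | COc1cc(C=O)ccc1O[Si](C(C)C)(C(C)C)C(C)C
F2 | step 14 | (R)-4-benzyl-3-(pent-4-ynoyl)oxazolidin-2-one | C#CCCC(=O)N1[C@H](Cc2ccccc2)COC1=O
F3 | step 14 | (R)-4-benzyl-3-{(2R,3R)-3-hydroxy-3-[3-methoxy-4-(triisopropylsilyloxy)phenyl]-2-(prop-2-yn-1-yl)propanoyl}oxazolidin-2-one | COc1cc([C@H](O)[C@@H](CC#C)C(=O)N2[C@H](Cc3ccccc3)COC2=O)ccc1O[Si](C(C)C)(C(C)C)C(C)C
F4 | step 14 | (1R,2S)-1-[3-methoxy-4-(triisopropylsilyloxy)phenyl]-2-(prop-2-yn-1-yl)propane-1,3-diol | COc1cc([C@H](O)[C@@H](CC#C)CO)ccc1O[Si](C(C)C)(C(C)C)C(C)C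
F5 | step 14 | (2S)-2-{(R)-hydroxy[3-methoxy-4-(triisopropylsilyloxy)phenyl]methyl}pent-4-yn-1-yl acetate | COc1cc([C@H](O)[C@@H](CC#C)COC(C)=O)ccc1O[Si](C(C)C)(C(C)C)C(C)C
F6 | step 14 | {(2R,3S)-2-[3-methoxy-4-(triisopropylsilyloxy)phenyl]-3,4-dihydro-2H-pyran-3-yl}methyl acetate | COc1cc([C@@H]2OC=CC[C@H]2COC(C)=O)ccc1O[Si](C(C)C)(C(C)C)C(C)C
F7 | step 14 | {(2R,3S)-5-iodo-2-[3-methoxy-4-(triisopropylsilyloxy)phenyl]-3,4-dihydro-2H-pyran-3-yl}methyl acetate | COc1cc([C@@H]2OC=C(I)C[C@H]2COC(C)=O)ccc1O[Si](C(C)C)(C(C)C)C(C)C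
F8 | step 14 | 1-[5-(triisopropylsilyloxy)-1-benzofuran-6-yl]ethanone | CC(=O)c1cc2occc2cc1O[Si](C(C)C)(C(C)C)C(C)C
F9 | step 14 | 1-[2-(4,4,5,5-tetramethyl-1,3,2-dioxaborolan-2-yl)-5-(triisopropylsilyloxy)-1-benzofuran-6-yl]ethanone | CC(=O)c1cc2oc(B3OC(C)(C)C(C)(C)O3)cc2cc1O[Si](C(C)C)(C(C)C)C(C)C
F10 | step 14 | {(2R,3S)-5-[6-acetyl-5-(triisopropylsilyloxy)-1-benzofuran-2-yl]-2-[3-methoxy-4-(triisopropylsilyloxy)phenyl]-3,4-dihydro-2H-pyran-3-yl}methyl acetate | COc1cc([C@@H]2OC=C(c3cc4cc(O[Si](C(C)C)(C(C)C)C(C)C)c(C(C)=O)cc4o3)C[C@H]2COC(C)=O)ccc1O[Si](C(C)C)(C(C)C)C(C)C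
F11 | step 12 | 1-{2-[(E)-2-(4,4,5,5-tetramethyl-1,3,2-dioxaborolan-2-yl)vinyl]-5-(triisopropylsilyloxy)-1-benzofuran-6-yl}ethanone | CC(=O)c1cc2oc(/C=C/B3OC(C)(C)C(C)(C)O3)cc2cc1O[Si](C(C)C)(C(C)C)C(C)C
F12 | step 12 | potassium (E)-{2-[6-acetyl-5-(triisopropylsilyloxy)-1-benzofuran-2-yl]vinyl}trifluoroborate | CC(=O)c1cc2oc(/C=C/[B-](F)(F)F)cc2cc1O[Si](C(C)C)(C(C)C)C(C)C.[K+]
F0 | step 4 | none | none
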